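Take as a working assumption that J lost equals Q made, as the overall equation says, so that J left is the charge less Q. Then define the reach y of a run as the natural log of J charged over J left. With a rate proportional to J and L, and L staying at work, y grows with L times time.

| flask | J | L | time |
|---|---|---|---|
| Saturday's | 250 mM | 13.0 mM |  |
| Wednesday's | 120 mM | 13.0 mM |  |
| Monday's | 250 mM | 19.0 mM |  |
| Tuesday's | 250 mM | 32.0 mM | 88 min |

| run | time / min | [Q] / mM |
|---|---|---|
| Saturday's run | 6.7 | 13.6 |
| Saturday's run | 20 | 33.8 |
| Saturday's run | 39 | 59.2 |
| Saturday's run | 62 | 75.1 |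
| Saturday's run | 88 | 83.5 |
| Wednesday's run | 6.7 | 6.8 |
| Wednesday's run | 20 | 19.3 |
| Wednesday's run | 39 | 31.4 |
| Wednesday's run | 62 | 41.9 |
| Wednesday's run | 88 | 47.9 |
| Monday's run | 6.7 | 16.4 |
| Monday's run | 20 | 49.1 |
| Monday's run | 39 | 78.4 |
| Monday's run | 62 | 97.4 |
| Monday's run | 88 | 101.6 |

(each reading ± 0.8 mM)

- Overall: J -> Q, with L as catalyst.
- Constant volume, constant temperature.
- Bound and free are read together.
- An order is taken over about fifteen percent of the charge, up and down.

- reaction order in [J] at the outset, round the charge of the Saturday's run, defined at two percent of the J turned into Q (one fixed amount of Q, the same in the runs compared)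
- reaction order in [L] at the outset, round the charge of the Saturday's run, defined at two percent of the J turned into Q
- Q in the Tuesday's run at 88 min, as a share of the J charged

Read the coefficient w, reach per L per minute, from Saturday's first reading: 0.642 M⁻¹ min⁻¹, with that reading's scatter in it. But Saturday's reach at 88 min is 0.553 of what w promises. Call this the working share m, and treat it as the mean share of L at work over the run.

Replace the Q curve by its mean too. Saturday's time-mean Q, counted from zero, is 55.1 mM, so its wear is 0.0146 mM⁻¹: wear (catalyst deactivation, as a reading) being the excess of the inverse of m over one, per mM of mean Q. Wednesday's run gives 0.0145 mM⁻¹, so hold wear constant.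

For Tuesday's run, let mean Q stand to final Q as in Saturday's, 0.660. Starting from half the charge, one pass gives 55.9% and a second 53.7%. I commit to that second figure, and I have no separate reckoning for the orders.

The forecast gives 0.9 (0.72 to 1.05) in J, 0.85 (0.55 to 1.1) in L, and 41.5% (39.5% to 45%) for Tuesday's run, which is less than mine. Its ground: “Because the plateau scales with J and hardly with L, this looks like a reversible reaction near equilibrium, not catalyst death.”

The flask gives 0.77 in J, 1.0 in L, and 50.1% for Tuesday's run.

    L + J ⇌ LJ (2.352 M⁻¹ min⁻¹, 1.068 min⁻¹)
    LJ → Q + L (0.5916 min⁻¹)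
    L + Q → Wa + Q (0.2862 M⁻¹ min⁻¹)
    Q → Jy (0.003654 min⁻¹)

With L and J together in Saturday's run, the path through LJ made Q at 1.9 mM min⁻¹ once two percent of the J had turned. With Q present, L + Q → Wa ran, and Q → Jy ran beside it. Tuesday's result reads back as a working share of 0.385, against 0.425 reckoned. Saturday's wear of 0.0146 mM⁻¹, put through the same two passes for Monday's run, gives 38.5% and then 42.7% of Monday's charge at 88 min, where Monday's reading is 40.6%.

The earlier runs and the new flask stem from a simulated flask on assumed constants, and the scatter is random.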